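Remark: read from the SMILES, the free carbinol (ring-A chain) is S and the acylated carbinol (ring-B chain) is R. Both centres carry the same three substituents, so the two halves are of opposite absolute sense and are made from separate chiral sources.

## Structural features

The target is an acyclic ester of two C17 alkylresorcinol units. Ring A is a 2,4-dihydroxy-6-alkylbenzoate (carboxyl on C1, hydroxyls on C2 and C4, chain on C6) and ring B is a 5-alkylbenzene-1,3-diol. Each ring carries an unbranched undecyl chain oxygenated at its eighth carbon (C8 on the ring-A chain, C8′ on the ring-B chain), so each carbinol sits between a propyl group and a seven-methylene tether. The units are joined only by the ester between the ring-A carboxyl and O8′, while the C8 hydroxyl stays free. The stereocentres C8 (S) and C8′ (R) are twelve bonds apart and cannot influence each other. Fragile points are the four free phenols, the ready decarboxylation of a free 2,4-dihydroxybenzoic acid, and the need to acylate only one of two near-identical secondary hydroxyls. The real difficulty is the ester: its acyl carbon is flanked by two ortho substituents (OH on C2, alkyl on C6) and must be joined to a secondary carbinol bearing two long chains, the worst case for acyl-transfer esterification. The key step exploits the fact that ring A, with oxygen on C2 and C4 and the carboxyl on C1 next to the alkylated C6, is exactly the aldol-folding product of a 3,5,7-trioxoalkanoate. Ring bond C1–C6 and the O8′–acyl bond can therefore both be made from an acyclic precursor whose acyl carbon is still unhindered.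

## Logic of the disconnections

23 back to 22. No skeletal bond is cut: three O–CH2Ph bonds are re-installed (two on ring B, one on O8) and two C=C bonds are re-introduced (C10=C11 of the ring-A chain, C1′=C2′ of the ring-B chain). This lets one hydrogenation finish the synthesis, lets the propyl terminus of the ring-A chain be carried as an allyl group, and lets the ring-B chain be attached as a styrene. The forward step must cleave one secondary alkyl benzyl ether without touching the non-benzylic ester.

22 back to 19 and 9 (key disconnection). Two bonds are cut together: the ester bond O8′–C(acyl) and the ring-A bond C1–C6. Ring A unfolds to the open-chain triketo ester 21, which is traced to the acylketene 20 and to its masked, storable form 19. The cut removes the hindered ester and the aromatic ring in one operation, splits 22 into two halves of similar size, and needs no protection of the ring-A phenols because they do not yet exist. The forward step demands that the hydroxyl of 9 is the only free OH present, that intermolecular capture of 20 beats its self-cyclisation, and that the chain folds by C2-to-C7 aldol closure only.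

19 back to 12 and 17. The C3–C4 bond of the dioxoalkyl side chain is cut (a Claisen-type acylation). This separates the achiral polyketide head from the chiral lipid tail at the oxidation level needed for folding. The forward step demands acylation at the terminal carbon of dianion 18 without over-addition, hence an N-methoxy-N-methyl amide as acyl donor.

17 back to 16, 15 and 13. After two functional-group changes (amide to ester, benzyl ether to alcohol), the C9–C10 bond of 15 is cut between the carbinol and the allyl group. 13 already holds the seven methylenes and the acyl terminus in the right place, and the allyl group becomes the propyl end. The forward step sets C9 by reagent control on an unbranched aldehyde and must leave the methyl ester alone.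

12 back to 10. The bond between the 6-methyl carbon of 10 and an acetyl carbonyl is cut (vinylogous Claisen acylation). The demand is γ-selective C-acylation of dienolate 11.

9 back to 6 and 7. The C10=C11 bond of 9 is cut (Wittig). Ring B is bought with both phenols already benzylated in 7. The forward step must form the ylide in the presence of the free hydroxyl (one extra equivalent of base); the alkene geometry is irrelevant.

6 back to 4, then 1 and 2. The C–P bond and then the C5–C6 bond of 4 are cut. The stereocentre is bought in 2 and is never touched, because the nucleophile attacks the unsubstituted epoxide carbon. The forward step needs selective magnesium insertion into C–Br over C–Cl in 1 and terminal attack on 2.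

## Other disconnections considered

Alternative 1: the first idea is to cut only the ester bond O8′–C(acyl) at the end. The forward step would be a Mitsunobu esterification (inversion) of 2,4-bis(benzyloxy)-6-[(8S)-8-(benzyloxy)undecyl]benzoic acid A1 with (4S)-11-[3,5-bis(benzyloxy)phenyl]undecan-4-ol A2, or acylation of 9 by the acid chloride of A1. The carboxyl of A1 has two ortho substituents, so addition to the acyl carbon is sterically retarded. The Mitsunobu variant has to displace at a carbinol flanked by two long chains, where elimination competes. A1 also needs a preformed arene with three protected oxygens and a separately attached chain, so ring A and the ester cost two separate sequences. The chosen plan makes both in one step with no ring-A protecting groups.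

Alternative 2: cut the C5–C6 bond of each undecyl chain and join it by anodic mixed Kolbe coupling. For the ring-B half, 6-[3,5-bis(benzyloxy)phenyl]hexanoic acid A3 and (4R)-4-acetoxyheptanoic acid A4 would give (4R)-11-[3,5-bis(benzyloxy)phenyl]undecan-4-yl acetate A5. A mixed Kolbe coupling is statistical and needs one acid in large excess. The dialkoxyarene of A3 is expected to be oxidised at a lower potential than the carboxylate, so ring and benzylic oxidation would compete. The step also does nothing for the hindered ester, so the real difficulty is left for a later step of the Alternative 1 type.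

Alternative 3: cut ring A across C1–C2 and C5–C6 and build it by Diels–Alder reaction on a preformed, unhindered alkynoate ester. (4R)-11-[3,5-Bis(benzyloxy)phenyl]undecan-4-yl (11S)-11-(benzyloxy)tetradec-2-ynoate A6 and 1-methoxy-1,3-bis(trimethylsilyloxy)buta-1,3-diene A7 would give the resorcylate after loss of methanol. The regiochemistry is right and the ester is again made before the ring. However, a β-alkyl alkynoate is a weak dienophile and would need prolonged heating at which the bis-silyl diene is labile. A6 also needs a C14 alkynoic acid and a separate esterification. The chosen aldol folding is intramolecular, runs at room temperature, is driven by aromatisation, and merges ester formation with unmasking of the chain.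

Key step: step 9

## Steps

Step 1
Reactants: 1 1-bromo-5-chloropentane; 2 (R)-2-propyloxirane
Product: 4 (4R)-10-chlorodecan-4-ol, via (5-chloropentyl)magnesium bromide 3 (not isolated)
Conditions: 1, Mg, THF, 25–35 °C; then CuI (10 mol%), 2, THF, −30 → 0 °C; aq. NH4Cl
Reagents that add atoms: none
Why: Magnesium inserts into C–Br far faster than into C–Cl, and the copper-catalysed Grignard opening of a monosubstituted epoxide is an SN2 attack at the unsubstituted CH2, so no bond at the stereocentre of 2 is broken and its R configuration becomes C4 of 4.

Step 2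
Reactants: 4 (4R)-10-chlorodecan-4-ol
Product: 6 [(7R)-7-hydroxydecyl]triphenylphosphonium iodide, via (4R)-10-iododecan-4-ol 5 (not isolated)
Conditions: NaI, PPh3, MeCN, reflux
Reagents that add atoms: triphenylphosphine, c1ccc(cc1)P(c1ccccc1)c1ccccc1; sodium iodide, [Na+].[I-]
Why: Finkelstein exchange turns the primary chloride into the iodide, which quaternises triphenylphosphine by SN2; the secondary hydroxyl and the remote stereocentre are spectators.

Step 3
Reactants: 6 [(7R)-7-hydroxydecyl]triphenylphosphonium iodide; 7 3,5-bis(benzyloxy)benzaldehyde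
Product: 9 (4R,10Z)-11-[3,5-bis(benzyloxy)phenyl]undec-10-en-4-ol, via sodium alkoxide ylide 8 (not isolated)
Conditions: NaN(SiMe3)2 (2.2 equiv), THF, −78 → 0 °C; then 7, −78 °C → rt
Reagents that add atoms: none
Why: Wittig olefination: the first equivalent of base takes the hydroxyl proton and the second forms the non-stabilised ylide, which should add to the aryl aldehyde to give mainly the Z alkene; the geometry is immaterial because the alkene is hydrogenated in step 10.

Step 4
Reactants: 10 2,2,6-trimethyl-4H-1,3-dioxin-4-one
Product: 12 2,2-dimethyl-6-(2-oxopropyl)-4H-1,3-dioxin-4-one, via lithium dienolate 11 (not isolated)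
Conditions: LiN(SiMe3)2, THF, −78 °C; then AcCl (0.5 equiv), −78 °C; aq. HCl
Reagents that add atoms: acetyl chloride, CC(Cl)=O
Why: Vinylogous Claisen acylation: deprotonation of the 6-methyl group gives the dienolate, which is C-acylated at its γ-carbon; half an equivalent of acid chloride is used because the more acidic product consumes a second equivalent of dienolate.

Step 5
Reactants: 13 methyl 9-oxononanoate
Product: 15 methyl (9R)-9-hydroxydodec-11-enoate, via borinic ester 14 (not isolated)
Conditions: (−)-Ipc2BOMe, CH2=CHCH2MgBr, Et2O, 0 °C → rt, Mg salts filtered off; then 13, Et2O, −100 °C; then 3 M NaOAc, 30% H2O2, rt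
Reagents that add atoms: allylmagnesium bromide, C=CC[Mg]Br
Why: Brown asymmetric allylboration through a closed chair transition state; the isopinocampheyl groups of the (+)-α-pinene series should direct the allyl group to the Si face of the unbranched aldehyde, which gives 9R (allyl outranks the ester chain), and the salt-free reagent at −100 °C is chosen for the highest facial selectivity while leaving the methyl ester untouched.

Step 6
Reactants: 15 methyl (9R)-9-hydroxydodec-11-enoate
Product: 16 methyl (9R)-9-(benzyloxy)dodec-11-enoate
Conditions: BnOC(=NH)CCl3, TfOH (5 mol%), CH2Cl2–cyclohexane, 0 °C → rt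
Reagents that add atoms: benzyl 2,2,2-trichloroacetimidate, ClC(Cl)(Cl)C(=N)OCc1ccccc1
Why: Acid-catalysed O-benzylation with the trichloroacetimidate transfers benzyl to oxygen without breaking the C9–O bond, so the configuration is kept, and it avoids the basic conditions that would enolise or cleave the ester.

Step 7
Reactants: 16 methyl (9R)-9-(benzyloxy)dodec-11-enoate
Product: 17 (9R)-9-(benzyloxy)-N-methoxy-N-methyldodec-11-enamide
Conditions: MeNHOMe·HCl, iPrMgCl, THF, −20 → 0 °C
Reagents that add atoms: N,O-dimethylhydroxylamine hydrochloride, CNOC.Cl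
Why: Direct ester-to-Weinreb-amide aminolysis by the magnesium amide formed in the flask; the benzyl ether, the terminal alkene and the remote stereocentre are inert.

Step 8
Reactants: 12 2,2-dimethyl-6-(2-oxopropyl)-4H-1,3-dioxin-4-one; 17 (9R)-9-(benzyloxy)-N-methoxy-N-methyldodec-11-enamide
Product: 19 6-[(12R)-12-(benzyloxy)-2,4-dioxopentadec-14-en-1-yl]-2,2-dimethyl-4H-1,3-dioxin-4-one, via dilithium dianion 18 (not isolated)
Conditions: 12 (2 equiv), LiN(iPr)2 (4.2 equiv), THF, −78 °C; then 17, −78 → −40 °C; aq. NH4Cl
Reagents that add atoms: none
Why: Claisen-type acylation of a 1,3-dicarbonyl dianion at its more basic terminal carbon; the chelated tetrahedral adduct of the Weinreb amide should stop the reaction at the ketone stage, and excess dianion absorbs the acidic proton of the product.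

Step 9
Reactants: 19 6-[(12R)-12-(benzyloxy)-2,4-dioxopentadec-14-en-1-yl]-2,2-dimethyl-4H-1,3-dioxin-4-one; 9 (4R,10Z)-11-[3,5-bis(benzyloxy)phenyl]undec-10-en-4-ol
Product: 22 (4R,10Z)-11-[3,5-bis(benzyloxy)phenyl]undec-10-en-4-yl 2-[(8R)-8-(benzyloxy)undec-10-en-1-yl]-4,6-dihydroxybenzoate, via acylketene 20 (not isolated), via triketo ester 21 (not isolated)
Conditions: PhMe, 110 °C; then Cs2CO3, iPrOH–CH2Cl2, rt; then AcOH
Reagents that add atoms: none
Why: Heating 19 should cause a retro-[4+2] loss of acetone from the dioxinone to give acylketene 20, whose sp carbon carries no ortho substituents and is captured by the only free hydroxyl present, that of 9, to give triketo ester 21. The C4–O bond of 9 is not broken, so the R configuration is retained. Carbonate then forms the enolate at C2 of 21 (the most acidic position, between the ester and the C3 ketone), which attacks the C7 ketone in a 6-(enolendo)-exo-trig aldol closure; loss of water and enolisation of the C3 and C5 carbonyls give ring A. The closest known reaction type is the thermolysis of 6-(2,4-dioxoalkyl)-1,3-dioxin-4-ones in the presence of alcohols followed by base-mediated aromatisation to 6-alkyl-2,4-dihydroxybenzoates. No stereocentre is formed, and the two existing ones are remote spectators. The step needs chemoselectivity for one hydroxyl, secured by the benzyl ethers on O8 and on ring B, and intermolecular capture in preference to self-cyclisation of 20 to a pyranone, favoured by a slight excess of 9 at high concentration. It also needs the C2-to-C7 aldol mode in preference to Claisen or lactone closure, which would have to expel the alkoxide of 9 and are disfavoured under mild carbonate conditions. Aromatisation makes the sequence irreversible.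

Step 10
Reactants: 22 (4R,10Z)-11-[3,5-bis(benzyloxy)phenyl]undec-10-en-4-yl 2-[(8R)-8-(benzyloxy)undec-10-en-1-yl]-4,6-dihydroxybenzoate
Product: 23 (4R)-11-(3,5-dihydroxyphenyl)undecan-4-yl 2,4-dihydroxy-6-[(8S)-8-hydroxyundecyl]benzoate
Conditions: H2 (1 atm), Pd(OH)2/C, EtOAc–EtOH, rt
Reagents that add atoms: none
Why: Catalytic hydrogenation saturates both alkenes and hydrogenolyses the three benzyl ethers, while the ester oxygen sits on a non-benzylic carbon and should survive; no stereocentre is touched, and C8 is named S only because allyl has become propyl.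

## Compound list

1 | 1-bromo-5-chloropentane | ClCCCCCBr | starting material
2 | (R)-2-propyloxirane | CCC[C@@H]1CO1 | starting material
3 | (5-chloropentyl)magnesium bromide | ClCCCCC[Mg]Br | intermediate
4 | (4R)-10-chlorodecan-4-ol | CCC[C@@H](O)CCCCCCCl | intermediate
5 | (4R)-10-iododecan-4-ol | CCC[C@@H](O)CCCCCCI | intermediate
6 | [(7R)-7-hydroxydecyl]triphenylphosphonium iodide | CCC[C@@H](O)CCCCCC[P+](c1ccccc1)(c1ccccc1)c1ccccc1.[I-] | intermediate
7 | 3,5-bis(benzyloxy)benzaldehyde | O=Cc1cc(OCc2ccccc2)cc(OCc2ccccc2)c1 | starting material
8 | sodium (4R)-10-(triphenyl-λ5-phosphanylidene)decan-4-olate (alkoxide ylide) | CCC[C@@H]([O-])CCCCCC=P(c1ccccc1)(c1ccccc1)c1ccccc1.[Na+] | intermediate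
9 | (4R,10Z)-11-[3,5-bis(benzyloxy)phenyl]undec-10-en-4-ol | CCC[C@@H](O)CCCCC/C=C\c1cc(OCc2ccccc2)cc(OCc2ccccc2)c1 | intermediate
10 | 2,2,6-trimethyl-4H-1,3-dioxin-4-one | CC1=CC(=O)OC(C)(C)O1 | starting material
11 | lithium 2,2-dimethyl-6-methylidene-6H-1,3-dioxin-4-olate (dienolate of 10) | C=C1C=C([O-])OC(C)(C)O1.[Li+] | intermediate
12 | 2,2-dimethyl-6-(2-oxopropyl)-4H-1,3-dioxin-4-one | CC(=O)CC1=CC(=O)OC(C)(C)O1 | intermediate
13 | methyl 9-oxononanoate | COC(=O)CCCCCCCC=O | starting material
14 | methyl (9R)-9-[(diisopinocampheylboranyl)oxy]dodec-11-enoate (borinic ester) | C=CC[C@H](OB([C@@H]1C[C@@H]2C[C@H]([C@H]1C)C2(C)C)[C@@H]1C[C@@H]2C[C@H]([C@H]1C)C2(C)C)CCCCCCCC(=O)OC | intermediate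
15 | methyl (9R)-9-hydroxydodec-11-enoate | C=CC[C@H](O)CCCCCCCC(=O)OC | intermediate
16 | methyl (9R)-9-(benzyloxy)dodec-11-enoate | C=CC[C@H](OCc1ccccc1)CCCCCCCC(=O)OC | intermediate
17 | (9R)-9-(benzyloxy)-N-methoxy-N-methyldodec-11-enamide | C=CC[C@H](OCc1ccccc1)CCCCCCCC(=O)N(C)OC | intermediate
18 | dilithium dianion of 12 (deprotonated at C1 and C3 of the 2-oxopropyl group) | [Li+].[Li+].[CH2-]C(=O)[CH-]C1=CC(=O)OC(C)(C)O1 | intermediate
19 | 6-[(12R)-12-(benzyloxy)-2,4-dioxopentadec-14-en-1-yl]-2,2-dimethyl-4H-1,3-dioxin-4-one | C=CC[C@H](OCc1ccccc1)CCCCCCCC(=O)CC(=O)CC1=CC(=O)OC(C)(C)O1 | intermediate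
20 | (15R)-15-(benzyloxy)-3,5,7-trioxooctadeca-1,17-dien-1-one (acylketene) | C=CC[C@H](OCc1ccccc1)CCCCCCCC(=O)CC(=O)CC(=O)C=C=O | intermediate
21 | (4R,10Z)-11-[3,5-bis(benzyloxy)phenyl]undec-10-en-4-yl (15R)-15-(benzyloxy)-3,5,7-trioxooctadec-17-enoate (triketo ester) | C=CC[C@H](OCc1ccccc1)CCCCCCCC(=O)CC(=O)CC(=O)CC(=O)O[C@H](CCC)CCCCC/C=C\c1cc(OCc2ccccc2)cc(OCc2ccccc2)c1 | intermediate
22 | (4R,10Z)-11-[3,5-bis(benzyloxy)phenyl]undec-10-en-4-yl 2-[(8R)-8-(benzyloxy)undec-10-en-1-yl]-4,6-dihydroxybenzoate | C=CC[C@H](OCc1ccccc1)CCCCCCCc1cc(O)cc(O)c1C(=O)O[C@H](CCC)CCCCC/C=C\c1cc(OCc2ccccc2)cc(OCc2ccccc2)c1 | intermediate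
23 | (4R)-11-(3,5-dihydroxyphenyl)undecan-4-yl 2,4-dihydroxy-6-[(8S)-8-hydroxyundecyl]benzoate | CCC[C@H](O)CCCCCCCc1cc(O)cc(O)c1C(=O)O[C@H](CCC)CCCCCCCc1cc(O)cc(O)c1 | target

## Step count and least certain steps

Total: 10 steps. Longest linear sequence: 6 steps (13 → 15 → 16 → 17 → 19 → 22 → 23; steps 5, 6, 7, 8, 9, 10). The ring-B branch (steps 1–3) and the dioxinone head (step 4) join at steps 9 and 8.

Step 9 (key step). The most likely failure is loss of the acylketene to self-capture before the hindered secondary hydroxyl of 9 reaches it. The enol oxygen of its own 5-ketone can close to a 4-hydroxy-2-pyranone, and ketene dimerisation is also possible. During the base treatment, lactone closure with expulsion of 9 could also compete with the aldol, because all three processes are intramolecular and the desired capture is bimolecular. The fallback separates ring formation from ester formation and sets out from 19. Treatment with Et3N in CH2Cl2 at rt should cyclo-aromatise 19 with the dioxinone ring kept, to give 5-[(8R)-8-(benzyloxy)undec-10-en-1-yl]-7-hydroxy-2,2-dimethyl-4H-1,3-benzodioxin-4-one F1. Benzylation of its phenol (BnBr, K2CO3, acetone) gives 7-(benzyloxy)-5-[(8R)-8-(benzyloxy)undec-10-en-1-yl]-2,2-dimethyl-4H-1,3-benzodioxin-4-one F2. 9 is then deprotonated with NaN(SiMe3)2 in THF and added to F2, whose tied-back acetonide carbonyl is opened by the alkoxide with loss of acetone and retention at the carbinol. This gives (4R,10Z)-11-[3,5-bis(benzyloxy)phenyl]undec-10-en-4-yl 4-(benzyloxy)-2-[(8R)-8-(benzyloxy)undec-10-en-1-yl]-6-hydroxybenzoate F3. Hydrogenation of F3 under the conditions of step 10 returns to the route at 23.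

Step 8. The strongly basic dianion 18 may deprotonate the α-methylene of 17 instead of adding to it, or may be acylated on oxygen; both consume the valuable amide without forming the C–C bond. The fallback replaces the Claisen acylation by aldol addition and oxidation; it sets out from 16 and 12. Reduction of 16 with iBu2AlH at −78 °C gives (9R)-9-(benzyloxy)dodec-11-enal F4. Its addition to dianion 18 (from 12 and LiN(iPr)2) gives 6-[(12R)-12-(benzyloxy)-4-hydroxy-2-oxopentadec-14-en-1-yl]-2,2-dimethyl-4H-1,3-dioxin-4-one F5 as both C4 epimers. Oxidation with Dess–Martin periodinane returns to the route at 19.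

Step 5. Facial selectivity on an unbranched aldehyde may be incomplete. Because C8 and C8′ of the final product are twelve bonds apart, the resulting minor stereoisomer could not be removed later. The fallback takes the stereocentre from a resolved epoxide and sets out from 13. Corey–Chaykovsky methylenation (Me3S+ I−, KOtBu, DMSO) gives racemic methyl 8-(oxiran-2-yl)octanoate F6. Jacobsen hydrolytic kinetic resolution with the enantiomer of (salen)Co(OAc) that hydrolyses the S epoxide leaves methyl 8-[(2R)-oxiran-2-yl]octanoate F7 and converts the rest into methyl (9S)-9,10-dihydroxydecanoate F8, which is separated. Opening of F7 at its terminal carbon with CH2=CHMgBr and CuI (10 mol%) in THF at −40 °C returns to the route at 15.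

Step 10. Hydrogenolysis of the secondary alkyl benzyl ether on O8 is expected to be much slower than that of the two aryl benzyl ethers, and forcing it may begin to saturate the electron-rich rings. The fallback removes the last benzyl group by a Lewis-acid mechanism and sets out from 22. Brief hydrogenation over Pd/C in EtOAc saturates both alkenes and frees the ring-B phenols, giving (4R)-11-(3,5-dihydroxyphenyl)undecan-4-yl 2-[(8S)-8-(benzyloxy)undecyl]-4,6-dihydroxybenzoate F9. Treatment of F9 with BCl3 and pentamethylbenzene in CH2Cl2 at −78 °C cleaves the remaining ether, with the benzyl cation trapped by the arene, and returns to the route at 23.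

## Further compounds

F1 | step 9 | 5-[(8R)-8-(benzyloxy)undec-10-en-1-yl]-7-hydroxy-2,2-dimethyl-4H-1,3-benzodioxin-4-one | C=CC[C@H](OCc1ccccc1)CCCCCCCc1cc(O)cc2OC(C)(C)OC(=O)c12
F2 | step 9 | 7-(benzyloxy)-5-[(8R)-8-(benzyloxy)undec-10-en-1-yl]-2,2-dimethyl-4H-1,3-benzodioxin-4-one | C=CC[C@H](OCc1ccccc1)CCCCCCCc1cc(OCc3ccccc3)cc2OC(C)(C)OC(=O)c12
F3 | step 9 | (4R,10Z)-11-[3,5-bis(benzyloxy)phenyl]undec-10-en-4-yl 4-(benzyloxy)-2-[(8R)-8-(benzyloxy)undec-10-en-1-yl]-6-hydroxybenzoate | C=CC[C@H](OCc1ccccc1)CCCCCCCc1cc(OCc2ccccc2)cc(O)c1C(=O)O[C@H](CCC)CCCCC/C=C\c1cc(OCc2ccccc2)cc(OCc2ccccc2)c1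
F4 | step 8 | (9R)-9-(benzyloxy)dodec-11-enal | C=CC[C@H](OCc1ccccc1)CCCCCCCC=O
F5 | step 8 | 6-[(12R)-12-(benzyloxy)-4-hydroxy-2-oxopentadec-14-en-1-yl]-2,2-dimethyl-4H-1,3-dioxin-4-one (both C4 epimers) | C=CC[C@H](OCc1ccccc1)CCCCCCCC(O)CC(=O)CC1=CC(=O)OC(C)(C)O1
F6 | step 5 | racemic methyl 8-(oxiran-2-yl)octanoate | COC(=O)CCCCCCCC1CO1
F7 | step 5 | methyl 8-[(2R)-oxiran-2-yl]octanoate | COC(=O)CCCCCCC[C@@H]1CO1
F8 | step 5 | methyl (9S)-9,10-dihydroxydecanoate | COC(=O)CCCCCCC[C@H](O)CO
F9 | step 10 | (4R)-11-(3,5-dihydroxyphenyl)undecan-4-yl 2-[(8S)-8-(benzyloxy)undecyl]-4,6-dihydroxybenzoate | CCC[C@H](OCc1ccccc1)CCCCCCCc1cc(O)cc(O)c1C(=O)O[C@H](CCC)CCCCCCCc1cc(O)cc(O)c1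
A1 | alternative 1 | 2,4-bis(benzyloxy)-6-[(8S)-8-(benzyloxy)undecyl]benzoic acid | CCC[C@H](OCc1ccccc1)CCCCCCCc1cc(OCc2ccccc2)cc(OCc2ccccc2)c1C(=O)O
A2 | alternative 1 | (4S)-11-[3,5-bis(benzyloxy)phenyl]undecan-4-ol | CCC[C@H](O)CCCCCCCc1cc(OCc2ccccc2)cc(OCc2ccccc2)c1
A3 | alternative 2 | 6-[3,5-bis(benzyloxy)phenyl]hexanoic acid | OC(=O)CCCCCc1cc(OCc2ccccc2)cc(OCc2ccccc2)c1
A4 | alternative 2 | (4R)-4-acetoxyheptanoic acid | CCC[C@@H](OC(C)=O)CCC(=O)O
A5 | alternative 2 | (4R)-11-[3,5-bis(benzyloxy)phenyl]undecan-4-yl acetate | CCC[C@@H](OC(C)=O)CCCCCCCc1cc(OCc2ccccc2)cc(OCc2ccccc2)c1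
A6 | alternative 3 | (4R)-11-[3,5-bis(benzyloxy)phenyl]undecan-4-yl (11S)-11-(benzyloxy)tetradec-2-ynoate | CCC[C@H](OCc1ccccc1)CCCCCCCC#CC(=O)O[C@H](CCC)CCCCCCCc1cc(OCc2ccccc2)cc(OCc2ccccc2)c1
A7 | alternative 3 | 1-methoxy-1,3-bis(trimethylsilyloxy)buta-1,3-diene | COC(O[Si](C)(C)C)=CC(=C)O[Si](C)(C)C
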